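The key step exploits the quinone ring (C1–C4, C4a, C8a): C1(=O)–C2(CH3) is the carbonyl and α-carbon of a propiophenone already bonded to C8a, and C3–C4(=O) is ethoxyacetylene, whose oxygen becomes the C4 oxygen. In step 1 a photoredox-generated α-keto radical at C2 adds to the alkyne (C2–C3) and the resulting vinyl radical closes onto the arene (C4–C4a), so two non-naphthalene pieces give the 1,4-dioxygenated 2-methylnaphthalene in one operation. The C7 chlorine then becomes a vinyl handle for B-alkyl Suzuki union with an (E)-alkenyl iodide whose diol comes from Sharpless epoxidation of geraniol and stereospecific epoxide hydrolysis; acetylation and oxidative dealkylation finish.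

Key step: step 1

Remarks on the chemistry
- Locants are those of the naphthoquinone: C1(=O) next to C2(CH3), C4(=O) next to C3–H, side chain on C7.
- Compound 1 is used as the commercial racemate; its stereocenter disappears on aromatization in step 1.
- In step 10 the two quinone oxygens are counted as coming from water (aryl–oxygen cleavage), the ether oxygens leaving as ethanol.
- ppy = 2-phenylpyridinato.

Step 1
Reactants: 1 2-bromo-1-(3-chlorophenyl)propan-1-one; 2 ethoxyethyne
Product: 4 7-chloro-1,4-diethoxy-2-methylnaphthalene, via free naphthol 3 (not isolated)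
Conditions: 2 (3 equiv), fac-Ir(ppy)3 (1 mol%), 2,6-lutidine (1.5 equiv), MeCN, 450 nm LEDs, rt, Ar; then EtI, Cs2CO3, DMF, 50 °C
Reagents that add atoms: iodoethane CCI
Why: Proposed new method: the photoexcited iridium complex reduces the C–Br bond of 1 to an electrophilic α-keto radical at C2, which adds to the unsubstituted carbon of the electron-rich ynol ether 2 (C2–C3) to give an α-ethoxyvinyl radical that attacks the ortho carbon of the aroyl ring (C4–C4a); the cyclohexadienyl radical is oxidized by the tetravalent iridium species, loses H+ and tautomerizes to naphthol 3, which is O-ethylated in the same flask before air can oxidize it. The closest known reaction type is the visible-light photoredox radical benzannulation of 2-bromo-1,3-dicarbonyl compounds with aryl- and alkylacetylenes to 1-naphthols; neither a simple secondary α-bromo aryl ketone nor an alkoxyacetylene partner has been shown. The single new ring (six-membered) closes by homolytic aromatic substitution, a 6-endo-type attack of the vinyl radical on the arene counted along the C4a–C8a bond. No stereocenter is formed and the one in racemic 1 is erased on aromatization. The step needs addition at the CH terminus of the alkyne, secured by the polarity match and by oxygen stabilization of the vinyl radical, and closure para rather than ortho to chlorine, secured by the chlorine that flanks the other ortho carbon and would sit peri to the C4 ethoxy group.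

Step 2
Reactants: 4 7-chloro-1,4-diethoxy-2-methylnaphthalene
Product: 5 7-ethenyl-1,4-diethoxy-2-methylnaphthalene
Conditions: CH2=CHBF3K (1.5 equiv), Pd(OAc)2 (2 mol%), RuPhos (4 mol%), K2CO3 (3 equiv), THF/H2O (9:1), 85 °C
Reagents that add atoms: potassium vinyltrifluoroborate C=C[B-](F)(F)F.[K+]
Why: Suzuki–Miyaura vinylation with a trifluoroborate, in which the electron-rich dialkylbiarylphosphine should let zerovalent palladium insert into the electron-rich aryl chloride.

Step 3
Reactants: 6 geraniol
Product: 7 (2R,3R)-2,3-epoxygeraniol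
Conditions: Ti(OiPr)4 (5 mol%), D-(−)-diethyl tartrate (7.5 mol%), t-BuOOH (2 equiv, decane), 4 Å MS, CH2Cl2, −20 °C
Reagents that add atoms: tert-butyl hydroperoxide CC(C)(C)OO
Why: Sharpless asymmetric epoxidation, in which the D-tartrate ligand should deliver oxygen to the face of the allylic alcohol that gives the (2R,3R)-epoxide (L-(+)-tartrate gives the 2S,3S enantiomer) while the remote trisubstituted alkene is not touched.

Step 4
Reactants: 7 (2R,3R)-2,3-epoxygeraniol
Product: 8 (2R,3S)-3,7-dimethyloct-6-ene-1,2,3-triol
Conditions: HClO4 (5 mol%), THF/H2O (3:1), 0 °C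
Reagents that add atoms: water O
Why: acid-catalysed epoxide hydrolysis, in which water should attack the more substituted C3 of the protonated epoxide from the rear (borderline SN2), inverting C3 from R to S while the C2–O bond is untouched and C2 stays R.

Step 5
Reactants: 8 (2R,3S)-3,7-dimethyloct-6-ene-1,2,3-triol
Product: 10 (2S)-6-methyl-2-[(2R)-oxiran-2-yl]hept-5-en-2-ol, via primary tosylate 9 (not isolated)
Conditions: TsCl (1.05 equiv), Et3N, Bu2SnO (2 mol%), CH2Cl2, 0 °C; then K2CO3, MeOH, 0 °C, short reaction time
Reagents that add atoms: none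
Why: tin-catalysed selective sulfonylation of the primary hydroxyl followed by intramolecular Williamson closure (3-exo-tet) from the C2 oxygen, which breaks no bond at either stereocenter; the mild base and short time should prevent Payne equilibration.

Step 6
Reactants: 10 (2S)-6-methyl-2-[(2R)-oxiran-2-yl]hept-5-en-2-ol
Product: 12 (5R,6S)-6,10-dimethylundec-9-en-1-yne-5,6-diol, via silylalkyne diol 11 (not isolated)
Conditions: TMSC≡CCH3 (3 equiv), n-BuLi (3 equiv), THF, −78 to −20 °C; 10, DMPU, −78 to −20 °C; then MeOH, K2CO3, rt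
Reagents that add atoms: 1-(trimethylsilyl)propyne CC#C[Si](C)(C)C
Why: the propargylic lithium reagent should open the terminal epoxide at its unsubstituted carbon (SN2) without touching either stereocenter, and basic methanolysis then removes the C-silyl group.

Step 7
Reactants: 12 (5R,6S)-6,10-dimethylundec-9-en-1-yne-5,6-diol
Product: 14 (1E,5R,6S)-1-iodo-2,6,10-trimethylundeca-1,9-diene-5,6-diol, via alkenylalane 13 (not isolated)
Conditions: AlMe3 (5 equiv), Cp2ZrCl2 (0.5 equiv), CH2Cl2, 0 °C to rt; then I2 (1.1 equiv), THF, −30 °C; aq. potassium sodium tartrate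
Reagents that add atoms: trimethylaluminium C[Al](C)C; iodine II
Why: Negishi zirconium-catalysed methylalumination adds CH3 and Al syn across the terminal alkyne with Al at the terminus, and iodinolysis with retention should give the (E)-iodide; the hydroxyls are carried as aluminium alkoxides and the trisubstituted alkene is inert.

Step 8
Reactants: 5 7-ethenyl-1,4-diethoxy-2-methylnaphthalene; 14 (1E,5R,6S)-1-iodo-2,6,10-trimethylundeca-1,9-diene-5,6-diol
Product: 16 (3E,7R,8S)-1-(5,8-diethoxy-7-methylnaphthalen-2-yl)-4,8,12-trimethyltrideca-3,11-diene-7,8-diol, via alkylborane 15 (not isolated)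
Conditions: 5 (1.4 equiv), 9-BBN (1.5 equiv), THF, 0 °C to rt; then aq. Cs2CO3 (3 equiv), 14, PdCl2(dppf) (5 mol%), AsPh3 (10 mol%), DMF, rt
Reagents that add atoms: none
Why: anti-Markovnikov hydroboration of the aryl-vinyl group followed by B-alkyl Suzuki–Miyaura coupling, which proceeds with retention of the (E)-alkenyl iodide geometry and tolerates the free diol.

Step 9
Reactants: 16 (3E,7R,8S)-1-(5,8-diethoxy-7-methylnaphthalen-2-yl)-4,8,12-trimethyltrideca-3,11-diene-7,8-diol
Product: 17 (3E,7R,8S)-1-(5,8-diethoxy-7-methylnaphthalen-2-yl)-8-hydroxy-4,8,12-trimethyltrideca-3,11-dien-7-yl acetate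
Conditions: Ac2O (1.5 equiv), pyridine, DMAP (5 mol%), CH2Cl2, 0 °C to rt
Reagents that add atoms: acetic anhydride CC(=O)OC(C)=O
Why: DMAP-catalysed acylation should be selective for the secondary hydroxyl over the hindered tertiary one, leaves both stereocenters untouched, and is placed before the oxidation so that no free 1,2-diol meets tetravalent cerium.

Step 10
Reactants: 17 (3E,7R,8S)-1-(5,8-diethoxy-7-methylnaphthalen-2-yl)-8-hydroxy-4,8,12-trimethyltrideca-3,11-dien-7-yl acetate
Product: 18 chabrolonaphthoquinone B
Conditions: (NH4)2Ce(NO3)6 (2.5 equiv), MeCN/H2O (2:1), 0 °C, 15 min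
Reagents that add atoms: water O
Why: oxidative dealkylation of the hydroquinone diethyl ether, in which two one-electron oxidations by tetravalent cerium with water attack at C1 and C4 release ethanol and should give the quinone, the acetate, tertiary alcohol and isolated alkenes being far harder to oxidize than the dialkoxynaphthalene.

Compound list
1 | 2-bromo-1-(3-chlorophenyl)propan-1-one (racemic) | CC(Br)C(=O)c1cccc(Cl)c1 | starting material
2 | ethoxyethyne (ethoxyacetylene) | C#COCC | starting material
3 | 7-chloro-4-ethoxy-2-methylnaphthalen-1-ol (formed in the flask in step 1) | CCOc1cc(C)c(O)c2cc(Cl)ccc12 | intermediate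
4 | 7-chloro-1,4-diethoxy-2-methylnaphthalene | CCOc1cc(C)c(OCC)c2cc(Cl)ccc12 | intermediate
5 | 7-ethenyl-1,4-diethoxy-2-methylnaphthalene | CCOc1cc(C)c(OCC)c2cc(C=C)ccc12 | intermediate
6 | geraniol, (2E)-3,7-dimethylocta-2,6-dien-1-ol | CC(C)=CCC/C(C)=C/CO | starting material
7 | (2R,3R)-2,3-epoxygeraniol, [(2R,3R)-3-methyl-3-(4-methylpent-3-en-1-yl)oxiran-2-yl]methanol | OC[C@H]1O[C@]1(C)CCC=C(C)C | intermediate
8 | (2R,3S)-3,7-dimethyloct-6-ene-1,2,3-triol | OC[C@@H](O)[C@@](C)(O)CCC=C(C)C | intermediate
9 | (2R,3S)-2,3-dihydroxy-3,7-dimethyloct-6-en-1-yl 4-methylbenzenesulfonate (formed in the flask in step 5) | Cc1ccc(cc1)S(=O)(=O)OC[C@@H](O)[C@@](C)(O)CCC=C(C)C | intermediate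
10 | (2S)-6-methyl-2-[(2R)-oxiran-2-yl]hept-5-en-2-ol | C1O[C@H]1[C@@](C)(O)CCC=C(C)C | intermediate
11 | (5R,6S)-6,10-dimethyl-1-(trimethylsilyl)undec-9-en-1-yne-5,6-diol (formed in the flask in step 6) | C[Si](C)(C)C#CCC[C@@H](O)[C@@](C)(O)CCC=C(C)C | intermediate
12 | (5R,6S)-6,10-dimethylundec-9-en-1-yne-5,6-diol | C#CCC[C@@H](O)[C@@](C)(O)CCC=C(C)C | intermediate
13 | (1E,5R,6S)-alkenyl(dimethyl)alane with both hydroxyls as dimethylaluminium alkoxides (formed in the flask in step 7) | C/C(CC[C@@H](O[Al](C)C)[C@@](C)(O[Al](C)C)CCC=C(C)C)=C\[Al](C)C | intermediate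
14 | (1E,5R,6S)-1-iodo-2,6,10-trimethylundeca-1,9-diene-5,6-diol | I/C=C(\C)CC[C@@H](O)[C@@](C)(O)CCC=C(C)C | intermediate
15 | 9-[2-(5,8-diethoxy-7-methylnaphthalen-2-yl)ethyl]-9-borabicyclo[3.3.1]nonane (formed in the flask in step 8) | CCOc1cc(C)c(OCC)c2cc(CCB3C4CCCC3CCC4)ccc12 | intermediate
16 | (3E,7R,8S)-1-(5,8-diethoxy-7-methylnaphthalen-2-yl)-4,8,12-trimethyltrideca-3,11-diene-7,8-diol | CCOc1cc(C)c(OCC)c2cc(CC/C=C(\C)CC[C@@H](O)[C@@](C)(O)CCC=C(C)C)ccc12 | intermediate
17 | (3E,7R,8S)-1-(5,8-diethoxy-7-methylnaphthalen-2-yl)-8-hydroxy-4,8,12-trimethyltrideca-3,11-dien-7-yl acetate | CCOc1cc(C)c(OCC)c2cc(CC/C=C(\C)CC[C@@H](OC(C)=O)[C@@](C)(O)CCC=C(C)C)ccc12 | intermediate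
18 | chabrolonaphthoquinone B, (3E,7R,8S)-8-hydroxy-4,8,12-trimethyl-1-(7-methyl-5,8-dioxo-5,8-dihydronaphthalen-2-yl)trideca-3,11-dien-7-yl acetate | CC(=O)O[C@H](CC/C(C)=C/CCc1ccc2c(c1)C(=O)C(C)=CC2=O)[C@@](C)(O)CCC=C(C)C | target

Total step count: 10.
Longest linear sequence: 8 steps (6 to 18, steps 3–10).

Steps most likely to fail

Step 1 (Proposed new method). The α-ethoxyvinyl radical may be intercepted before it closes onto the arene, by one-electron oxidation to a ketenium ion or by bromine-atom transfer. Closure may also occur at the chlorine-flanked ortho carbon or at the ipso carbon, and the electron-rich naphthol may be over-oxidized before it is ethylated. The fallback is known xanthate group-transfer radical chemistry; it sets out from 1 and comes back at 4. Displacement of bromide in 1 with potassium O-ethyl carbonodithioate (acetone) should give S-[1-(3-chlorophenyl)-1-oxopropan-2-yl] O-ethyl carbonodithioate F1. Dilauroyl peroxide-initiated addition to vinyl pivalate (1,2-dichloroethane, reflux) should give 4-(3-chlorophenyl)-1-[(ethoxycarbonothioyl)sulfanyl]-3-methyl-4-oxobutyl 2,2-dimethylpropanoate F2. Stoichiometric dilauroyl peroxide should close the acyloxyalkyl radical onto the arene to 6-chloro-3-methyl-4-oxo-1,2,3,4-tetrahydronaphthalen-1-yl 2,2-dimethylpropanoate F3. p-TsOH in refluxing toluene should eliminate pivalic acid and, after tautomerization, give 7-chloro-2-methylnaphthalen-1-ol F4. (KSO3)2NO in buffered aqueous acetone should oxidize this para to the hydroxyl to 7-chloro-2-methylnaphthalene-1,4-dione F5. Reduction with Na2S2O4 and ethylation of the hydroquinone in the same flask (EtI, K2CO3, DMF, under N2) should give 4.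

Step 4. Carbocation character at the tertiary carbon may cost stereochemical fidelity at C3, and attack at C2 would erode enantiopurity. The fallback sets out from 6 and comes back at 8. Sharpless epoxidation of 6 with L-(+)-diethyl tartrate should give (2S,3S)-2,3-epoxygeraniol F6. Treatment with 0.5 M NaOH in t-BuOH/H2O at 75 °C should effect Payne rearrangement (intramolecular SN2 at C2, inversion) and hydroxide opening of the terminal epoxide at C1. This delivers the same triol 8 with no substitution at the tertiary carbon.

Step 7. The aluminium diolate may retard carbometalation or protonate the alkenylalane, and the alkoxide may undergo iodocyclization onto the remote alkene during iodinolysis. The fallback sets out from 12 and comes back at 14. TESOTf and 2,6-lutidine should give (5R,6S)-6,10-dimethyl-5,6-bis[(triethylsilyl)oxy]undec-9-en-1-yne F7. The same methylalumination and iodinolysis should give (1E,5R,6S)-1-iodo-2,6,10-trimethyl-5,6-bis[(triethylsilyl)oxy]undeca-1,9-diene F8. Bu4NF in THF should then give 14.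

Further compounds
F1 | step 1 | S-[1-(3-chlorophenyl)-1-oxopropan-2-yl] O-ethyl carbonodithioate (racemic) | CCOC(=S)SC(C)C(=O)c1cccc(Cl)c1
F2 | step 1 | 4-(3-chlorophenyl)-1-[(ethoxycarbonothioyl)sulfanyl]-3-methyl-4-oxobutyl 2,2-dimethylpropanoate (diastereomer mixture) | CCOC(=S)SC(CC(C)C(=O)c1cccc(Cl)c1)OC(=O)C(C)(C)C
F3 | step 1 | 6-chloro-3-methyl-4-oxo-1,2,3,4-tetrahydronaphthalen-1-yl 2,2-dimethylpropanoate (diastereomer mixture) | CC1CC(OC(=O)C(C)(C)C)c2ccc(Cl)cc2C1=O
F4 | step 1 | 7-chloro-2-methylnaphthalen-1-ol | Cc1ccc2ccc(Cl)cc2c1O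
F5 | step 1 | 7-chloro-2-methylnaphthalene-1,4-dione | CC1=CC(=O)c2ccc(Cl)cc2C1=O
F6 | step 4 | (2S,3S)-2,3-epoxygeraniol | OC[C@@H]1O[C@@]1(C)CCC=C(C)C
F7 | step 7 | (5R,6S)-6,10-dimethyl-5,6-bis[(triethylsilyl)oxy]undec-9-en-1-yne | C#CCC[C@@H](O[Si](CC)(CC)CC)[C@@](C)(O[Si](CC)(CC)CC)CCC=C(C)C
F8 | step 7 | (1E,5R,6S)-1-iodo-2,6,10-trimethyl-5,6-bis[(triethylsilyl)oxy]undeca-1,9-diene | I/C=C(\C)CC[C@@H](O[Si](CC)(CC)CC)[C@@](C)(O[Si](CC)(CC)CC)CCC=C(C)C
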